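All runs stem from a simulated flask with made-up constants; noise was put on by code.

The pitfall is to carry a percentage from one run to the next. One intermediate parts into two species, target and by-product, so the balance has a concentration in it, and a percentage read at one charge does not hold at another, even at the same temperature.

| setting | ochre | teal | ash | birch |
|---|---|---|---|---|
| starting material | 7.0 × 10⁻⁴ M | 0.0011 M | 5.0 × 10⁻⁴ M | 5.0 × 10⁻⁴ M |
| gas | 0.054 mM (held) | 0.054 mM (held) | 0.054 mM (held) | 0.054 mM (held) |
| temperature | 20 °C | 40 °C | 35 °C | 45 °C |
| remark | run made earlier | run made earlier |  |  |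
| time |  |  | 15 min | 15 min |

| run | time / min | isomer of the product / % | target / % | intermediate / % | starting material / % |
|---|---|---|---|---|---|
| ochre | 2.00 | 0.3 | 5.8 | 39.0 | 54.3 |
| ochre | 3.00 | 2.2 | 10.7 | 42.9 | 43.6 |
| ochre | 5.00 | 4.2 | 19.7 | 42.6 | 34.2 |
| ochre | 8.00 | 7.9 | 29.4 | 36.3 | 26.8 |
| ochre | 15.0 | 11.2 | 40.0 | 28.7 | 19.4 |
| ochre | 25.0 | 13.1 | 43.9 | 26.4 | 16.4 |
| teal | 1.00 | 4.9 | 16.0 | 21.1 | 58.6 |
| teal | 1.50 | 8.0 | 22.5 | 22.1 | 48.2 |
| teal | 2.50 | 9.9 | 28.9 | 22.9 | 37.4 |
| teal | 4.00 | 10.3 | 31.4 | 24.7 | 34.5 |
| teal | 8.00 | 10.8 | 30.9 | 24.9 | 33.5 |
| teal | 12.0 | 10.7 | 31.0 | 23.8 | 33.2 |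

(readings scatter by 0.5 percentage points)

- at the start none of reagent is dissolved
- what was read earlier has a scatter of 0.5 percentage points, one standard deviation
- on the list of suspects stand: starting material + reagent <-> intermediate; intermediate <-> target + by-product; target <-> isomer of the product; gas <-> reagent

- which of these there is most of at the end, counted by the starting material in it, ash (isomer of the product / target / intermediate / starting material)
- which of these there is most of at the end, counted by the starting material in it, birch (isomer of the product / target / intermediate / starting material)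
- final amount of the leader among these, as a percentage of the starting material charged, in ash
- final amount of the leader among these, as a percentage of the starting material charged, in birch

We start from teal, whose target stands at 31.4%, 30.9% and 31.0% in its last readings, flat within the scatter. Each target or isomer of the product has freed one by-product, so teal's last reading gives

[target][by-product]/[intermediate] = 0.597 mM

This is the release constant: target times by-product over intermediate, once the flask is at rest.

But it was read at 40 °C. Ochre's last reading, at 20 °C, gives 0.663 mM, and ochre is still moving, so this too is only a reading. Still, the two readings stand a factor of 1.11 apart, and we keep teal's.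

Teal also gives intermediate over starting material, 0.717, at the same held gas as ash and birch, and isomer over target, 0.345. With the charge of 5.0 × 10⁻⁴ M, the balance says that what is unreleased equals a hold-back number times the square of the released share:

hold-back number = 1.49
released share = 55.0%
target = 40.9%, starting material = 26.2%

That is our reckoning for teal's temperature. Ochre's last reading, put through the same balance at the same charge of 5.0 × 10⁻⁴ M, has a hold-back number of 0.941 and gives target 48.4%, more than teal's constants give. So we expect ash, which is colder than teal, above our figure and birch, which is warmer, below it, with target leading in both.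

Is this thermodynamic control? Teal is flat by 4.00 min, and 15 min is 3.75 times that. Ash stands closer to teal than to ochre in temperature, and birch is warmer than teal, so we accept it for both.

The forecast says target at 43% in ash and target at 38.4% in birch, reading “a chain of equilibria with dissolved reagent fixed by the held gas”. Its two numbers stand on either side of ours.

The flask gives target at 42.8% in ash and target at 38.5% in birch.

    starting material + reagent ⇌ intermediate (K = 16000 M⁻¹, k = 350 M⁻¹ s⁻¹, Ea = 44.0 kJ mol⁻¹, ΔH = −30.0 kJ mol⁻¹)
    intermediate ⇌ target + by-product (K = 6.20 × 10⁻⁴ M, k = 0.0140 s⁻¹, Ea = 90.0 kJ mol⁻¹, ΔH = −7.00 kJ mol⁻¹)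
    target ⇌ isomer of the product (K = 0.340, k = 0.0250 s⁻¹, Ea = 88.0 kJ mol⁻¹, ΔH = 6.00 kJ mol⁻¹)
    gas ⇌ reagent, rate k4*(csat - [reagent]) (kL = 0.460 s⁻¹)
    (constants at 35 °C)

In ash, target at 150 min is still 42.8%. The release constant as read in teal makes intermediate per target equal to by-product over the constant: in ash 0.480, against 0.462 found. A further flask like ash, charged with 3.0 × 10⁻⁴ M, ends with 1.98 × 10⁻⁴ M of by-product, so the constant gives 0.332, and that flask holds 15.7% intermediate against 49.3% target, a ratio of 0.318.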